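## Structural features

The target is a flavonol: benzene ring A is fused to a 4-pyranone ring C (a 4H-chromen-4-one), and a second benzene ring B is attached through the C2–C1' bond. The skeleton is flat and has no stereocentre, so nothing has to be controlled in three dimensions. Five oxygens sit on the periphery: O5 and O7 on ring A, the enolic O3 on ring C next to the C4 carbonyl, and the adjacent pair O3'/O4' on ring B. O3 and O4' are sulfate half-esters, while O5 (chelated to C4=O), O7 and O3' are free phenols. The fragile parts are the two sulfate monoesters (hydrolysed by acid, autocatalytically in the free-acid form), the electrophilic C2 of the pyranone (ring opening by hard nucleophiles) and the oxidisable catechol-type ring B. The real difficulty is regiochemical: five similar hydroxyls must be divided into two that are sulfated and three that are not, and the neighbours O3'/O4' are the hardest pair to tell apart. The key step works on this C3'–C4' edge: ring B is built from a two-carbon unit on C2 (C1'–C2') and a four-carbon furan piece (C3'–C6'), so the furan ring oxygen becomes the free O3' hydroxyl and the furan ether oxygen becomes the protected O4'.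

## Logic of the disconnections

22 ⇒ 20. The three benzylic C–O bonds at O5, O7 and O3' are cut, and the two sulfates change from acid to ammonium salt form (through 21). Benzyl ethers are cut here because hydrogenolysis is neutral and leaves S–O bonds alone, so the sulfates can be in place before the phenols are freed. The gain is that every earlier intermediate is an organic-soluble, fully protected compound. The forward step must cleave only benzylic C–O bonds, must not reduce C2=C3, and must generate the acid form cold and last.

20 ⇒ 19. The O3–S and O4'–S bonds are cut. In 19 only these two hydroxyls are free, so the regiochemistry of sulfation is decided by the protecting-group pattern and not by the reagent. The gain is a neutral, sulfur-free precursor. The forward step must drive the chelated, hindered O3–H to full conversion.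

19 ⇒ 18 ⇒ 17. The O4'–CH2 bond of the 4-methoxybenzyl ether and the O3–CH2 bond of the methoxymethyl ether are cut, then the O3'–CH2 bond of the benzyl ether. This swaps roles: O3' becomes a hydrogenolysable ether, and O3 and O4' are unmasked together by acid. The gain is 17, in which O3' is the only free hydroxyl. The acid step must spare the benzyl ethers, above all the one at O5, and must trap the benzylic cation.

17 ⇒ 12 + 15 (through 16). The C2'–C3' and C1'–C6' bonds are cut and O3' is reconnected to C6' as an oxygen bridge. This is the one cut in which the difference between O3' and O4' comes from the ring construction itself and not from selective protection of a catechol. The gain is that ring B shrinks to an ethynyl group on C2 and a monosubstituted furan. The forward step needs one orientation of the cycloaddition and one direction of bridge opening.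

15 ⇒ 13 + 14. The furan C3–O bond is cut, which leads to two purchasable compounds. The forward step is a copper-catalysed C–O coupling on a heteroaryl bromide, and the product is an acid-sensitive enol ether.

12 ⇒ 11 ⇒ 9 + 10. The C(sp)–Si bond is cut, then the C2–C(sp) bond. C2 is a vinylogous acyl carbon, so a sulfur leaving group there allows cross-coupling with a protected acetylene. The forward steps must activate the C2–S bond without opening the pyranone and must remove silicon without adding a nucleophile to the conjugated alkyne.

9 ⇒ 6 + 7 (through 8). The S–CH3, O1–C2 and C2–C3 bonds are cut. Ring C then comes from an ortho-hydroxyaryl ketone and a one-carbon electrophile at the carboxylic oxidation level, which leaves the needed sulfur on C2. The forward step requires the oxygen-bearing α-carbon to be deprotonated twice and the phenol to be free.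

6 ⇒ 5 ⇒ 2 (through 4 and 3) ⇒ 1. The O–CH2OMe bond is cut, then the α-C–O bond, then two O–benzyl bonds. O3 is introduced at the ketone stage because the α-carbon is nucleophilic there and no longer is once ring C exists. The forward steps must leave the chelated ortho-hydroxyl free (it becomes O1), oxidise the enol derivative and not the electron-rich arene, and alkylate the primary alcohol in preference to the chelated phenol.

## Other disconnections considered

Alternative 1: The cut removes both bonds of the C4 carbonyl (C4–C4a and C3–C4), so C4 comes from carbon monoxide A3.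
- **Forward step:** Pd(OAc)2 (a divalent palladium salt, reduced in the flask to zerovalent palladium) with a chelating bisphosphine and a base would join the aryl iodide 1,3,5-tris(benzyloxy)-2-iodobenzene A1, the gas A3 and the enolate of the ketone 1-[3-(benzyloxy)-4-(methoxymethoxy)phenyl]-2-(methoxymethoxy)ethan-1-one A2. The product is the 1,3-diketone A4, with a racemic, labile centre at C3; no ring closes.
- **In its favour:** it is the most convergent plan. Every carbon of the flavonol is in place after one step, both aromatic rings arrive as simple benzenes in A1 and A2, and carbonylative ketone α-arylation is a known reaction type.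
- **Against it:** A1 is electron-rich and flanked by two ortho ethers, so oxidative addition and insertion of A3 would be slow and direct α-arylation of A2 without A3 could compete. The α-alkoxy enolate of A2 can also be acylated on oxygen. The largest problem is that A4 has no free phenol for the O1–C2 closure. One ortho benzyl ether would have to be removed selectively beside two methoxymethyl acetals, and the chelation-controlled Lewis acids normally used for that would attack the acetals first.
- **Comparison:** after cyclodehydration and acid treatment this route would reach 19, so the end game is the same. On step count to 19 it should be better than the chosen plan. On the O3'/O4' distinction it depends on selective mono-protection of the catechol ketone from which A2 is made, which is reliable but external, whereas the chosen plan builds the distinction into the ring construction. On closing ring C it is weaker than the chosen plan, which keeps O1 free from the start.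

Alternative 2: The cut is the O1–C2 bond of ring C.
- **Forward step:** ICl would activate the triple bond of the ynone 3-[3-(benzyloxy)-4-(methoxymethoxy)phenyl]-1-[2,4,6-tris(benzyloxy)phenyl]prop-2-yn-1-one A5. An ortho benzyloxy oxygen attacks C2 in a 6-endo-dig closure, the benzyl group is lost from the resulting oxonium ion to chloride, and iodine ends on C3, giving the 3-iodoflavone A6.
- **In its favour:** iodocyclisation of ortho-alkoxyaryl ynones is a well-established ring C synthesis. The symmetry of ring A in A5 removes any regiochemical question, and O1 is freed and used in the same step, which alternative 1 cannot do. On precedent for the exact substrate class this ring-forming step is better than the chosen key step.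
- **Against it:** in A6, C3 carries iodine and not oxygen. O3 would need a further C–O bond formation at a hindered vinyl iodide between a carbonyl and an aryl group (borylation and oxidation, or copper-mediated hydroxylation), where loss of iodine without oxygenation is a known competing path. ICl can also iodinate the electron-rich positions of rings A and B of A5, and its Lewis acidity threatens the methoxymethyl ether.
- **Comparison:** the chosen plan carries O3 from the ketone stage, which is the safer treatment of that oxygen. Alternative 2 would deliver O3 directly as a free hydroxyl, which is an equal or slightly better end game, and would again converge on 19. Step counts should be similar. The O3'/O4' distinction again rests on catechol protection.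

Alternative 3: The cut takes O1–C8a and C4–C4a together, so ring A is supplied as an aryne.
- **Forward step:** CsF would release the aryne from the silyl triflate 3,5-bis(benzyloxy)-2-(trimethylsilyl)phenyl trifluoromethanesulfonate A7. The carboxylate of the acid (2Z)-3-[3-(benzyloxy)-4-(methoxymethoxy)phenyl]-2-(methoxymethoxy)prop-2-enoic acid A8 adds through oxygen at the aryne carbon remote from the flanking benzyloxy group. The aryl anion then attacks the acyl carbon, and collapse of the four-membered intermediate gives the 2'-hydroxychalcone A9; no ring closes.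
- **In its favour:** in A9, O1 arrives as a free phenol in the right place and O3 is present from the start. Oxa-Michael closure and dehydrogenation (I2 in DMSO) would then give the protected flavonol. The inductive effect of the flanking ether sets the regiochemistry by the same kind of polarity matching that the chosen key step uses, so the two plans are equal in kind on mechanism.
- **Against it:** A7 needs several steps of its own (ortho-halogenation, silylation, silyl migration, triflation), so ring A, which the chosen plan buys as 1, becomes the costly fragment. Protonation of the aryl anion would stop the sequence at the aryl ester, and A8 must also be prepared.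
- **Comparison:** on how O1 and O3 are handled it equals the chosen plan and is better than alternatives 1 and 2. On step economy it is probably equal or worse. Like the other two alternatives, it does not make the O3'/O4' distinction part of the ring construction.

Key step: step 8

Remark on the chemistry: the target is drawn as the free bis(hydrogen sulfate). Aryl hydrogen sulfates hydrolyse under their own acidity, so the sulfates are carried as triethylammonium salts and the acid form is released only in the last operation by cold cation exchange. For storage the salt form would be kept.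

## Steps

Step 1
Reactants: 1 2,4,6-trihydroxyacetophenone
Product: 2 1-[2,4-bis(benzyloxy)-6-hydroxyphenyl]ethan-1-one
Conditions: BnBr (2.05 equiv), K2CO3 (2.2 equiv), DMF, 0 °C → rt
Reagents that add atoms: benzyl bromide, BrCc1ccccc1
Why: Williamson etherification; after the para and one ortho hydroxyl are alkylated, the last ortho hydroxyl is held in a hydrogen bond to the carbonyl and should react much more slowly, which is the usual selectivity for phloroacetophenone.

Step 2
Reactants: 2 1-[2,4-bis(benzyloxy)-6-hydroxyphenyl]ethan-1-one
Product: 5 1-[2,4-bis(benzyloxy)-6-hydroxyphenyl]-2-hydroxyethan-1-one, via bis(trimethylsilyl) enol ether 3 (not isolated), via bis(trimethylsilyloxy) ketone 4 (not isolated)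
Conditions: LiN(SiMe3)2 (2.3 equiv), Me3SiCl (2.5 equiv), THF, −78 → 0 °C; mCPBA (1.1 equiv), NaHCO3, CH2Cl2, 0 °C; citric acid, MeOH, rt
Reagents that add atoms: 3-chloroperoxybenzoic acid (mCPBA), O=C(OO)c1cccc(Cl)c1; chlorotrimethylsilane, C[Si](C)(C)Cl (its atoms stay only in 3 and 4)
Why: Rubottom oxidation: double deprotonation and silylation cap the phenol and give the silyl enol ether 3, the peracid epoxidises the enol ether and a 1,4-silyl shift gives 4, and mild methanolysis removes both silyl groups. The enol ether is far more nucleophilic than the alkoxyarene, so the oxidant should act there first.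

Step 3
Reactants: 5 1-[2,4-bis(benzyloxy)-6-hydroxyphenyl]-2-hydroxyethan-1-one
Product: 6 1-[2,4-bis(benzyloxy)-6-hydroxyphenyl]-2-(methoxymethoxy)ethan-1-one
Conditions: MeOCH2Cl (1.2 equiv), iPr2NEt (1.5 equiv), CH2Cl2, 0 °C
Reagents that add atoms: chloromethyl methyl ether, COCCl
Why: Acetal formation by alkylation of the primary alcohol with the chloromethyl ether under hindered-amine conditions. The phenol is chelated to the ketone and is barely deprotonated by the amine at 0 °C, so it should stay free for the ring closure of step 4.

Step 4
Reactants: 6 1-[2,4-bis(benzyloxy)-6-hydroxyphenyl]-2-(methoxymethoxy)ethan-1-one; 7 carbon disulfide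
Product: 9 5,7-bis(benzyloxy)-3-(methoxymethoxy)-2-(methylsulfanyl)-4H-chromen-4-one, via 4-hydroxychromene-2-thione 8 (not isolated)
Conditions: KOtBu (3.3 equiv), CS2 (1.5 equiv), THF, 0 °C → rt; then MeI (3.3 equiv), 0 °C → rt
Reagents that add atoms: iodomethane, CI
Why: The ketone enolate is dithiocarboxylated by 7, the phenoxide closes ring C by addition–elimination at the dithiocarboxylate carbon with loss of hydrosulfide, and the soft sulfur of the anion of 8 is methylated. This is the known route from 2'-hydroxyaryl ketones to 2-(alkylthio)chromones, and benzyl and methoxymethyl ethers are inert to the base.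

Step 5
Reactants: 9 5,7-bis(benzyloxy)-3-(methoxymethoxy)-2-(methylsulfanyl)-4H-chromen-4-one; 10 ethynyltrimethylsilane
Product: 11 5,7-bis(benzyloxy)-3-(methoxymethoxy)-2-[(trimethylsilyl)ethynyl]-4H-chromen-4-one
Conditions: 10 (3 equiv), Pd(PPh3)4 (5 mol %), CuI (1.5 equiv), Et3N (3 equiv), DMF, 80 °C, sealed tube
Reagents that add atoms: none
Why: Desulfitative Sonogashira-type coupling of an electron-poor heteroaryl methyl thioether: thiophilic CuI activates the C2–S bond of the vinylogous thioester, zerovalent palladium inserts, the alkynyl group of deprotonated 10 is passed from copper to palladium and reductive elimination forms C2–C(sp). The thiolate is held as CuSMe, which is why CuI is used in stoichiometric amount.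

Step 6
Reactants: 11 5,7-bis(benzyloxy)-3-(methoxymethoxy)-2-[(trimethylsilyl)ethynyl]-4H-chromen-4-one
Product: 12 5,7-bis(benzyloxy)-2-ethynyl-3-(methoxymethoxy)-4H-chromen-4-one
Conditions: Bu4NF (1.1 equiv), AcOH (1.2 equiv), THF, 0 °C
Reagents that add atoms: none
Why: Fluoride-induced protodesilylation of the alkynylsilane. The acetic acid buffer keeps the medium from becoming basic, so no nucleophile should add to the pyranone or the conjugated alkyne.

Step 7
Reactants: 13 3-bromofuran; 14 4-methoxybenzyl alcohol
Product: 15 3-[(4-methoxyphenyl)methoxy]furan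
Conditions: 14 (2 equiv), CuI (10 mol %), 3,4,7,8-tetramethyl-1,10-phenanthroline (20 mol %), Cs2CO3 (1.5 equiv), toluene, 110 °C, sealed tube; base-washed silica
Reagents that add atoms: none
Why: Ullmann-type copper-catalysed C–O coupling of a heteroaryl bromide with a primary alcohol, the usual entry to 3-alkoxyfurans. The product is an acid-sensitive enol ether, so it is kept away from acid and used soon after purification.

Step 8
Reactants: 12 5,7-bis(benzyloxy)-2-ethynyl-3-(methoxymethoxy)-4H-chromen-4-one; 15 3-[(4-methoxyphenyl)methoxy]furan
Product: 17 5,7-bis(benzyloxy)-2-{3-hydroxy-4-[(4-methoxyphenyl)methoxy]phenyl}-3-(methoxymethoxy)-4H-chromen-4-one, via oxanorbornadiene cycloadduct 16 (not isolated)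
Conditions: 15 (3 equiv), 2,6-di-tert-butyl-4-methylphenol (cat.), toluene, 80 °C, sealed tube; then pyridinium 4-toluenesulfonate (10 mol %), CH2Cl2, 0 °C → rt
Reagents that add atoms: none
Why: A normal-electron-demand [4+2] cycloaddition joins the electron-rich furan 15 (diene) to the alkyne of 12, which is polarised through C2=C3 towards the C4 carbonyl so that its terminal carbon is the electrophilic end. The largest HOMO coefficient of 15 lies on the ring carbon next to the ether-bearing carbon, so that carbon bonds to the terminal alkyne carbon (C2'–C3') and the remote α-carbon bonds to the internal one (C1'–C6'), giving racemic 16 whether the addition is concerted and asynchronous or passes through a zwitterion. In 16, heat or the mild acid breaks the C6'–O bridge bond, because the allylic cation formed there is an oxocarbenium ion stabilised by the C4' ether oxygen; cleavage at C3' would give a cation that this oxygen cannot stabilise and whose charge would rest on C1' beside the electron-poor chromone. Loss of the C3' proton then aromatises ring B irreversibly and pulls the cycloaddition equilibrium forward. The closest known reaction type is the Diels–Alder reaction of 3-alkoxyfurans with acetylenic acceptors followed by acid-promoted isomerisation of the 7-oxanorbornadiene to a phenol. Ring B is closed by the intermolecular cycloaddition itself (two C–C bonds, suprafacial on both partners) and by no substitution step. No stereocentre is formed in 17; the two bridgehead centres of 16 are transient and disappear on aromatisation. The step needs one orientation of addition and one direction of bridge opening, both fixed by the ether group of 15 matched to the polarised alkyne, and the benzyl, 4-methoxybenzyl and methoxymethyl ethers should tolerate the weak acid in dry CH2Cl2.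

Step 9
Reactants: 17 5,7-bis(benzyloxy)-2-{3-hydroxy-4-[(4-methoxyphenyl)methoxy]phenyl}-3-(methoxymethoxy)-4H-chromen-4-one
Product: 18 5,7-bis(benzyloxy)-2-{3-(benzyloxy)-4-[(4-methoxyphenyl)methoxy]phenyl}-3-(methoxymethoxy)-4H-chromen-4-one
Conditions: BnBr (1.3 equiv), K2CO3 (2 equiv), DMF, rt
Reagents that add atoms: benzyl bromide, BrCc1ccccc1
Why: Williamson etherification of the only free hydroxyl, O3'–H; the other oxygens are all ethers.

Step 10
Reactants: 18 5,7-bis(benzyloxy)-2-{3-(benzyloxy)-4-[(4-methoxyphenyl)methoxy]phenyl}-3-(methoxymethoxy)-4H-chromen-4-one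
Product: 19 5,7-bis(benzyloxy)-2-[3-(benzyloxy)-4-hydroxyphenyl]-3-hydroxy-4H-chromen-4-one
Conditions: CF3CO2H/CH2Cl2 (1:4), pentamethylbenzene (3 equiv), 0 °C → rt; aqueous work-up
Reagents that add atoms: none
Why: Acidolysis: the 4-methoxybenzyl aryl ether ionises to a stabilised benzylic cation that is trapped by pentamethylbenzene in a Friedel–Crafts alkylation, and the methoxymethyl acetal is cleaved through its oxocarbenium ion. Plain benzyl ethers are stable to this acid at room temperature, and partial loss of the 5-O-benzyl group would be harmless because the chelated O5–H is not sulfated in step 11.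

Step 11
Reactants: 19 5,7-bis(benzyloxy)-2-[3-(benzyloxy)-4-hydroxyphenyl]-3-hydroxy-4H-chromen-4-one
Product: 20 bis(triethylammonium) 5,7-bis(benzyloxy)-2-[3-(benzyloxy)-4-(sulfonatooxy)phenyl]-4-oxo-4H-chromen-3-yl sulfate
Conditions: Et3N·SO3 (8 equiv), Et3N (2 equiv), DMF, 50 °C; Sephadex LH-20 (MeOH)
Reagents that add atoms: sulfur trioxide–triethylamine complex, CC[N+](CC)(CC)S(=O)(=O)[O-]
Why: O-Sulfation of a phenol and an enol hydroxyl by an amine–sulfur trioxide complex, the standard method for benzyl-protected flavonoids. Only O3–H and O4'–H are free, and excess reagent with mild heating is meant to carry the chelated O3–H to completion.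

Step 12
Reactants: 20 bis(triethylammonium) 5,7-bis(benzyloxy)-2-[3-(benzyloxy)-4-(sulfonatooxy)phenyl]-4-oxo-4H-chromen-3-yl sulfate
Product: 22 quercetin 3,4'-bis(hydrogen sulfate), via bis(triethylammonium) quercetin 3,4'-bissulfate 21 (not isolated)
Conditions: H2 (1 atm), Pd/C (10 wt %), MeOH/THF, Et3N (trace), rt; then Dowex 50WX8 (H+ form), H2O, 0 °C; freeze-drying
Reagents that add atoms: none
Why: Heterogeneous hydrogenolysis cleaves the three benzyl aryl ethers and leaves the sulfate monoesters and the C2=C3 bond of the flavonol intact. Cold exchange on a sulfonic acid resin then replaces the triethylammonium ions by protons.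

## Compound list

1 | 2,4,6-trihydroxyacetophenone | CC(=O)c1c(O)cc(O)cc1O | starting material
2 | 1-[2,4-bis(benzyloxy)-6-hydroxyphenyl]ethan-1-one | CC(=O)c1c(O)cc(OCc2ccccc2)cc1OCc1ccccc1 | intermediate
3 | {3,5-bis(benzyloxy)-2-[1-(trimethylsilyloxy)ethenyl]phenoxy}trimethylsilane | C=C(O[Si](C)(C)C)c1c(O[Si](C)(C)C)cc(OCc2ccccc2)cc1OCc1ccccc1 | intermediate
4 | 1-[2,4-bis(benzyloxy)-6-(trimethylsilyloxy)phenyl]-2-(trimethylsilyloxy)ethan-1-one | C[Si](C)(C)OCC(=O)c1c(O[Si](C)(C)C)cc(OCc2ccccc2)cc1OCc1ccccc1 | intermediate
5 | 1-[2,4-bis(benzyloxy)-6-hydroxyphenyl]-2-hydroxyethan-1-one | OCC(=O)c1c(O)cc(OCc2ccccc2)cc1OCc1ccccc1 | intermediate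
6 | 1-[2,4-bis(benzyloxy)-6-hydroxyphenyl]-2-(methoxymethoxy)ethan-1-one | COCOCC(=O)c1c(O)cc(OCc2ccccc2)cc1OCc1ccccc1 | intermediate
7 | carbon disulfide | S=C=S | starting material
8 | 5,7-bis(benzyloxy)-4-hydroxy-3-(methoxymethoxy)-2H-chromene-2-thione (present as its potassium salt; neutral form drawn) | S=c1oc2cc(OCc3ccccc3)cc(OCc3ccccc3)c2c(O)c1OCOC | intermediate
9 | 5,7-bis(benzyloxy)-3-(methoxymethoxy)-2-(methylsulfanyl)-4H-chromen-4-one | CSc1oc2cc(OCc3ccccc3)cc(OCc3ccccc3)c2c(=O)c1OCOC | intermediate
10 | ethynyltrimethylsilane | C#C[Si](C)(C)C | starting material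
11 | 5,7-bis(benzyloxy)-3-(methoxymethoxy)-2-[(trimethylsilyl)ethynyl]-4H-chromen-4-one | C[Si](C)(C)C#Cc1oc2cc(OCc3ccccc3)cc(OCc3ccccc3)c2c(=O)c1OCOC | intermediate
12 | 5,7-bis(benzyloxy)-2-ethynyl-3-(methoxymethoxy)-4H-chromen-4-one | C#Cc1oc2cc(OCc3ccccc3)cc(OCc3ccccc3)c2c(=O)c1OCOC | intermediate
13 | 3-bromofuran | Brc1ccoc1 | starting material
14 | 4-methoxybenzyl alcohol | COc1ccc(CO)cc1 | starting material
15 | 3-[(4-methoxyphenyl)methoxy]furan | COc1ccc(COc2ccoc2)cc1 | intermediate
16 | 5,7-bis(benzyloxy)-2-{5-[(4-methoxyphenyl)methoxy]-7-oxabicyclo[2.2.1]hepta-2,5-dien-2-yl}-3-(methoxymethoxy)-4H-chromen-4-one (racemate, one enantiomer drawn; the bridge fixes the two bridgeheads relative to each other) | O=c1c(OCOC)c(C4=C[C@@H]5O[C@H]4C=C5OCc6ccc(OC)cc6)oc2cc(OCc3ccccc3)cc(OCc3ccccc3)c12 | intermediate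
17 | 5,7-bis(benzyloxy)-2-{3-hydroxy-4-[(4-methoxyphenyl)methoxy]phenyl}-3-(methoxymethoxy)-4H-chromen-4-one | O=c1c(OCOC)c(-c2ccc(OCc3ccc(OC)cc3)c(O)c2)oc2cc(OCc3ccccc3)cc(OCc3ccccc3)c12 | intermediate
18 | 5,7-bis(benzyloxy)-2-{3-(benzyloxy)-4-[(4-methoxyphenyl)methoxy]phenyl}-3-(methoxymethoxy)-4H-chromen-4-one | O=c1c(OCOC)c(-c2ccc(OCc3ccc(OC)cc3)c(OCc3ccccc3)c2)oc2cc(OCc3ccccc3)cc(OCc3ccccc3)c12 | intermediate
19 | 5,7-bis(benzyloxy)-2-[3-(benzyloxy)-4-hydroxyphenyl]-3-hydroxy-4H-chromen-4-one | O=c1c(O)c(-c2ccc(O)c(OCc3ccccc3)c2)oc2cc(OCc3ccccc3)cc(OCc3ccccc3)c12 | intermediate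
20 | bis(triethylammonium) 5,7-bis(benzyloxy)-2-[3-(benzyloxy)-4-(sulfonatooxy)phenyl]-4-oxo-4H-chromen-3-yl sulfate | O=c1c(OS(=O)(=O)[O-])c(-c2ccc(OS(=O)(=O)[O-])c(OCc3ccccc3)c2)oc2cc(OCc3ccccc3)cc(OCc3ccccc3)c12.CC[NH+](CC)CC.CC[NH+](CC)CC | intermediate
21 | bis(triethylammonium) 5,7-dihydroxy-2-[3-hydroxy-4-(sulfonatooxy)phenyl]-4-oxo-4H-chromen-3-yl sulfate | O=c1c(OS(=O)(=O)[O-])c(-c2ccc(OS(=O)(=O)[O-])c(O)c2)oc2cc(O)cc(O)c12.CC[NH+](CC)CC.CC[NH+](CC)CC | intermediate
22 | quercetin 3,4'-bis(hydrogen sulfate): 5,7-dihydroxy-2-[3-hydroxy-4-(sulfooxy)phenyl]-4-oxo-4H-chromen-3-yl hydrogen sulfate | O=c1c(OS(=O)(=O)O)c(-c2ccc(OS(=O)(=O)O)c(O)c2)oc2cc(O)cc(O)c12 | target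

## Step count and least certain steps

Total: 12 steps. Longest linear sequence: 11 steps (steps 1–6 and 8–12); step 7 is a one-step branch.

**Step 8 (key step).**
- What may go wrong: the cycloaddition may be slow, because the alkyne of 12 is only a vinylogous acceptor and is further weakened by electron donation from O1 and O3. Long heating would then let the acid- and heat-sensitive enol ether 15 oligomerise or hydrolyse. The first C–C bond could also be followed by proton transfer instead of ring closure. Addition or bridge opening in the opposite sense is a smaller risk.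
- Fallback (ring B brought in intact by cross-coupling; sets out from 9, rejoins at 18, and makes steps 5–9 unnecessary): purchased 2-(benzyloxy)phenol would be brominated para to the hydroxyl (N-bromosuccinimide, MeCN, 0 °C) to 2-(benzyloxy)-4-bromophenol F1. Alkylation (4-methoxybenzyl chloride, K2CO3, DMF) would give 2-(benzyloxy)-4-bromo-1-[(4-methoxyphenyl)methoxy]benzene F2. Halogen–lithium exchange and borylation (n-BuLi, THF, −78 °C; B(OiPr)3; aqueous NH4Cl) would give {3-(benzyloxy)-4-[(4-methoxyphenyl)methoxy]phenyl}boronic acid F3. A Liebeskind–Srogl thioether–boronic acid coupling of 9 with F3 [Pd(PPh3)4, copper thiophene-2-carboxylate Cu(O2CC4H3S), THF, 50 °C] would then give 18 directly.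

**Step 5.**
- What may go wrong: oxidative addition into the C2–S bond of the electron-rich, 3-alkoxy-substituted thioether may be slow, so that alkyne homocoupling and copper- or base-induced desilylation outrun the cross-coupling.
- Fallback (the alkyne carbon is built by homologation and not by coupling; sets out from 6, rejoins at 12, same number of steps as steps 4–6): Claisen condensation of 6 with diethyl oxalate (NaOEt, EtOH/THF) and dehydration of the cyclic hemiketal under non-acidic conditions (MeSO2Cl, Et3N) would give ethyl 5,7-bis(benzyloxy)-3-(methoxymethoxy)-4-oxo-4H-chromene-2-carboxylate F4. Half-reduction (iBu2AlH, CH2Cl2, −78 °C) would give 5,7-bis(benzyloxy)-3-(methoxymethoxy)-4-oxo-4H-chromene-2-carbaldehyde F5. Ohira–Bestmann homologation of F5 (dimethyl (1-diazo-2-oxopropyl)phosphonate, K2CO3, MeOH, 0 °C) would give 12.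

**Step 2.**
- What may go wrong: incomplete enol silylation, or hydrolysis of the silyl enol ether before oxidation, would return 2. Peracid attack on the electron-rich ring, or Baeyer–Villiger insertion, would consume material.
- Fallback (oxidation with trivalent iodine on a capped phenol; sets out from 2, rejoins at 5): the phenol of 2 would be protected (NaH, MeOCH2Cl, THF) as 1-[2,4-bis(benzyloxy)-6-(methoxymethoxy)phenyl]ethan-1-one F6. Oxidation with PhI(OAc)2 and KOH in MeOH would give the α-hydroxy dimethyl acetal 2-[2,4-bis(benzyloxy)-6-(methoxymethoxy)phenyl]-2,2-dimethoxyethan-1-ol F7. Dilute HCl in MeOH/H2O would hydrolyse the ketal and remove the aryl acetal to give 5.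

**Step 10.**
- What may go wrong: the 4-methoxybenzyl cation may re-alkylate the electron-rich positions of ring A or ring B faster than the scavenger traps it, and the peri 5-O-benzyl ether may be partly lost on prolonged acid exposure.
- Fallback (oxidative removal without a free benzylic cation; sets out from 18, rejoins at 19): 2,3-dichloro-5,6-dicyano-1,4-benzoquinone in CH2Cl2/pH 7 buffer would give 5,7-bis(benzyloxy)-2-[3-(benzyloxy)-4-hydroxyphenyl]-3-(methoxymethoxy)-4H-chromen-4-one F8, and catalytic HCl in MeOH/THF would then remove the acetal to give 19.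

**Step 11.**
- What may go wrong: sulfation at the chelated O3–H may stop short and leave a 4'-monosulfate, and the enol sulfate may be lost during purification if the medium turns acidic.
- Fallback (neutral sulfate diesters carried to the end; sets out from 19, rejoins at 22, and replaces steps 11 and 12): 2,2,2-trichloroethyl chlorosulfate with Et3N and 4-(dimethylamino)pyridine in THF would give the bis(trichloroethyl) diester 5,7-bis(benzyloxy)-2-{3-(benzyloxy)-4-[(2,2,2-trichloroethoxy)sulfonyloxy]phenyl}-4-oxo-4H-chromen-3-yl 2,2,2-trichloroethyl sulfate F9. Transfer hydrogenolysis (Pd/C, HCO2NH4, MeOH) would remove the trichloroethyl and benzyl groups together and give diammonium 5,7-dihydroxy-2-[3-hydroxy-4-(sulfonatooxy)phenyl]-4-oxo-4H-chromen-3-yl sulfate F10. The cold cation exchange of step 12 would convert F10 into 22.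

## Further compounds

F1 | step 8 | 2-(benzyloxy)-4-bromophenol | Oc1ccc(Br)cc1OCc1ccccc1
F2 | step 8 | 2-(benzyloxy)-4-bromo-1-[(4-methoxyphenyl)methoxy]benzene | COc1ccc(COc2ccc(Br)cc2OCc2ccccc2)cc1
F3 | step 8 | {3-(benzyloxy)-4-[(4-methoxyphenyl)methoxy]phenyl}boronic acid | COc1ccc(COc2ccc(B(O)O)cc2OCc2ccccc2)cc1
F4 | step 5 | ethyl 5,7-bis(benzyloxy)-3-(methoxymethoxy)-4-oxo-4H-chromene-2-carboxylate | CCOC(=O)c1oc2cc(OCc3ccccc3)cc(OCc3ccccc3)c2c(=O)c1OCOC
F5 | step 5 | 5,7-bis(benzyloxy)-3-(methoxymethoxy)-4-oxo-4H-chromene-2-carbaldehyde | O=Cc1oc2cc(OCc3ccccc3)cc(OCc3ccccc3)c2c(=O)c1OCOC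
F6 | step 2 | 1-[2,4-bis(benzyloxy)-6-(methoxymethoxy)phenyl]ethan-1-one | CC(=O)c1c(OCOC)cc(OCc2ccccc2)cc1OCc1ccccc1
F7 | step 2 | 2-[2,4-bis(benzyloxy)-6-(methoxymethoxy)phenyl]-2,2-dimethoxyethan-1-ol | COC(CO)(OC)c1c(OCOC)cc(OCc2ccccc2)cc1OCc1ccccc1
F8 | step 10 | 5,7-bis(benzyloxy)-2-[3-(benzyloxy)-4-hydroxyphenyl]-3-(methoxymethoxy)-4H-chromen-4-one | O=c1c(OCOC)c(-c2ccc(O)c(OCc3ccccc3)c2)oc2cc(OCc3ccccc3)cc(OCc3ccccc3)c12
F9 | step 11 | 5,7-bis(benzyloxy)-2-{3-(benzyloxy)-4-[(2,2,2-trichloroethoxy)sulfonyloxy]phenyl}-4-oxo-4H-chromen-3-yl 2,2,2-trichloroethyl sulfate | O=c1c(OS(=O)(=O)OCC(Cl)(Cl)Cl)c(-c2ccc(OS(=O)(=O)OCC(Cl)(Cl)Cl)c(OCc3ccccc3)c2)oc2cc(OCc3ccccc3)cc(OCc3ccccc3)c12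
F10 | step 11 | diammonium 5,7-dihydroxy-2-[3-hydroxy-4-(sulfonatooxy)phenyl]-4-oxo-4H-chromen-3-yl sulfate | O=c1c(OS(=O)(=O)[O-])c(-c2ccc(OS(=O)(=O)[O-])c(O)c2)oc2cc(O)cc(O)c12.[NH4+].[NH4+]
A1 | alternative 1 | 1,3,5-tris(benzyloxy)-2-iodobenzene | Ic1c(OCc2ccccc2)cc(OCc2ccccc2)cc1OCc1ccccc1
A2 | alternative 1 | 1-[3-(benzyloxy)-4-(methoxymethoxy)phenyl]-2-(methoxymethoxy)ethan-1-one | COCOCC(=O)c1ccc(OCOC)c(OCc2ccccc2)c1
A3 | alternative 1 | carbon monoxide | [C-]#[O+]
A4 | alternative 1 | 1-[3-(benzyloxy)-4-(methoxymethoxy)phenyl]-2-(methoxymethoxy)-3-[2,4,6-tris(benzyloxy)phenyl]propane-1,3-dione (racemic, labile centre) | O=C(C(OCOC)C(=O)c1ccc(OCOC)c(OCc2ccccc2)c1)c1c(OCc2ccccc2)cc(OCc2ccccc2)cc1OCc1ccccc1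
A5 | alternative 2 | 3-[3-(benzyloxy)-4-(methoxymethoxy)phenyl]-1-[2,4,6-tris(benzyloxy)phenyl]prop-2-yn-1-one | O=C(C#Cc1ccc(OCOC)c(OCc2ccccc2)c1)c1c(OCc2ccccc2)cc(OCc2ccccc2)cc1OCc1ccccc1
A6 | alternative 2 | 5,7-bis(benzyloxy)-2-[3-(benzyloxy)-4-(methoxymethoxy)phenyl]-3-iodo-4H-chromen-4-one | O=c1c(I)c(-c2ccc(OCOC)c(OCc3ccccc3)c2)oc2cc(OCc3ccccc3)cc(OCc3ccccc3)c12
A7 | alternative 3 | 3,5-bis(benzyloxy)-2-(trimethylsilyl)phenyl trifluoromethanesulfonate | C[Si](C)(C)c1c(OCc2ccccc2)cc(OCc2ccccc2)cc1OS(=O)(=O)C(F)(F)F
A8 | alternative 3 | (2Z)-3-[3-(benzyloxy)-4-(methoxymethoxy)phenyl]-2-(methoxymethoxy)prop-2-enoic acid | COCO/C(=C\c1ccc(OCOC)c(OCc2ccccc2)c1)C(=O)O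
A9 | alternative 3 | (2Z)-1-[2,4-bis(benzyloxy)-6-hydroxyphenyl]-3-[3-(benzyloxy)-4-(methoxymethoxy)phenyl]-2-(methoxymethoxy)prop-2-en-1-one | COCO/C(=C\c1ccc(OCOC)c(OCc2ccccc2)c1)C(=O)c1c(O)cc(OCc2ccccc2)cc1OCc1ccccc1
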